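In the early hours of the north run you watch J, fed over 1.5 h, give D, and D give Q, while G barely shows.

all flasks: J 0.020 M (fed, over 1.5 h); E 1.7 mM (held)

| run | remark | time |
|---|---|---|
| north | the very flask that is asked about, followed so far; the fed solution adds 0.10 times the starting volume |  |
| flask | the fed solution adds 0.10 times the starting volume | 5.0 d |

north run (percent of the J charged)

| time / h | D / % | J / % | Q / % | G / % |
|---|---|---|---|---|
| 1.33 | 12.9 | 75.7 | 1.6 | 0.5 |
| 3.00 | 33.8 | 58.1 | 7.1 | 0 |
| 6.00 | 43.5 | 30.6 | 25.0 | 0.6 |
| 10.0 | 35.2 | 16.8 | 46.2 | 1.3 |

(standard deviation of a reading: 0.5 percentage points)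

1. the largest share of what was charged as J, at 5.0 d belongs to (D / Q / G / J)
2. the largest share itself, whichever of these holds it, in percent of the J charged

- every charge counts on the volume at the start, and the solution that is fed holds the whole dose
- what was read earlier has a scatter of 0.5 percentage points, one standard deviation
- at the start none of E is in solution
- percentages count the whole charge, also what has not yet gone in

The ladder starts with the feed. On the next rung, J falls from 3.00 h to 10.0 h with a half-life of 3.91 h, longer than the feed. Then come D and Q. From 1.33 h to 6.00 h, Q gains 0.151 h⁻¹ for each unit of D, while Q over D averages 0.358. From 6.00 h to 10.0 h the gain is 0.135 h⁻¹ at 0.905, smaller than before, which suggests that Q returns to D.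

Join these two ends with a straight line and the gain reaches zero where Q over D is 5.42, the equilibrium ratio as a rough, extrapolated reading. So the resting split, the share of the D-and-Q pair held as Q, is 84.4%. The same line gives the pair a relaxation half-life of 3.62 h. Both rungs are far shorter than 5.0 d, so I expect this flask to stand near its split by then. The top rung is G, at 1.3% after 10.0 h. I therefore reckon on Q leading, a little below the split, with J and G holding some of the charge.

The forecast gives Q at 72%, below my split, and says “The data cannot separate these”. The flask gives Q at 83.0%.

    J + X → G (k = 9.60 × 10⁻⁵ M⁻¹ s⁻¹)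
    J + Z ⇌ D + X (K = 36.0, k = 0.0420 M⁻¹ s⁻¹)
    E ⇌ Z, rate k3*(csat - [Z]) (kL = 0.0110 s⁻¹)
    D ⇌ Q (K = 7.70, k = 4.30 × 10⁻⁵ s⁻¹)

In this flask, the split applied to what J (2.81%) and G (3.48%) leave gives 79.1%, against 83.0%. The undoing of Q into D holds Q down: the run without that undoing reaches 98.1% instead of 83.0%. In the neighbour flask with 0.034 M of J, the split applied to what J (4.00%) and G (7.32%) leave gives 74.8%; the computed Q there is 78.6%.

The data come from a simulation for an exercise; scatter was added.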